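## Structural features

The target 13 is the vanillate (4-hydroxy-3-methoxybenzoate) ester of a guaiane alcohol. A cyclopentene (C1–C2–C3=C4(Me)–C5) and a cycloheptene (C5–C6–C7(iPr)–C8(O-acyl)–C9–C10(Me)=C1) share the C1–C5 bond; C11 is the isopropyl CH. The stereocenters are C5 (R, ring-fusion methine), C7 (R) and C8 (S). C7 and C8 are adjacent, with isopropyl and acyloxy trans; C5 is one methylene away from C7, and H5 and H8 lie on one face, H7 on the other. C1=C10 is tetrasubstituted and C3=C4 trisubstituted, and they form a skipped diene in which C2–H2 and C5–H are doubly allylic. Acid, strong base or metal hydrides can therefore move the diene into conjugation and erase C5; the free phenol and the aryl ester are the other fragile groups. The difficulty is placing two non-conjugated alkenes at fixed positions in a 5–7 bicycle while controlling three stereocenters. Only the C1–C5 bond separates the bicycle from a ten-membered carbocycle, and germacrone 1 already has that ring with both methyl groups, the C8 oxygen and the C7 isopropyl carbons. The key step exploits this by closing C1 onto C5 across the ring.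

## Logic of the disconnections

13 to 12: the phenolic O–acetyl bond is cut. The phenol must be masked while the acid is activated and while the sulfurane is used; an acetate adds no skeletal complexity. The forward step must cleave an aryl acetate without touching the alkyl aryl ester or the skipped diene.

12 to 11: the C3=C4 π bond is traced back to the C4 hydroxyl and a C3 hydrogen. This keeps the skipped diene out of all earlier steps and uses the tertiary alcohol left by the ring closure; 11 has a single alkene. The elimination must take a C3 hydrogen, not H5 (conjugated diene, loss of C5) and not a methyl hydrogen.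

11 to 7 and 9 (through 10), and 9 to 8: the acyl C–O8 bond is cut, which separates the terpene diol from the aromatic acid. The forward step must acylate a hindered secondary alcohol next to a free tertiary one.

7 to 6: the C7–H and C11–H bonds are removed, restoring C7=C11. C7 can then be set from its neighbour C8 by hydroxyl delivery of hydrogen, and the isopropylidene is what 1 provides. The hydrogenation must touch C7=C11 only, on the face of the C8 oxygen. For that reason it is placed before C3=C4 exists, when the only other alkene is the tetrasubstituted ring-fusion C1=C10.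

6 to 5: the O–Si bond is cut; the silyl group serves only the acid step.

5 to 4: the C1–C5 bond is cut, opening both rings to a ten-membered ring with a 4,5-epoxide and the C1=C10 alkene. The forward step must bond C1 to C5 with inversion at C5 and lose the C1 proton. The (4S,5S,8S) configuration of 4 maps onto (4S,5S,8S) in 5; the C5 descriptor is unchanged only because the priorities change.

4 to 3 to 2: the O–Si and C8–H bonds are cut, returning to the ketone. The reduction must give 8S under catalyst control and leave the epoxide intact.

2 to 1: the two epoxide C–O bonds are cut. Oxidising while the C8 ketone is still present lets the carbonyl deactivate C7=C11 (conjugated) and C1=C10 (closer to the carbonyl), so site selectivity rests on the substrate. The forward step must deliver the (4S,5S)-epoxide, which calls for the L-series fructose-derived ketone.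

## Other disconnections considered

Alternative 1: The C1=C10 bond (σ and π) is replaced by a C1–SO2–C10 bridge, so the seven-membered ring is traced back to the eight-membered cyclic sulfone A2 fused to the intact cyclopentene. In the forward direction, KOH on alumina with CBr2F2 would halogenate an α-carbon, the α′-carbanion would displace halide, and loss of the sulfur bridge would give the silyl ether A1 (Ramberg–Bäcklund contraction).
- In favour: the tetrasubstituted alkene can only form between the two carbons that carried sulfur. C3=C4, C5, C7 and C8 would be in place beforehand, so no late dehydration or selective hydrogenation is needed.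
- Against: both α-carbons of A2 are methines, the hardest case for halogenation and 1,3-elimination. The basic medium acts on a product with doubly allylic hydrogens, and difluorocarbene from CBr2F2 can add to the electron-rich alkenes. A2 has no cheap precursor and its three stereocenters must be built de novo.
- Comparison: on alkene placement this plan is the better one, since step 4 of the chosen route depends on which proton leaves. On stereocontrol it is weaker, because the chosen route takes C5 stereospecifically from an epoxide and C7 from C8. It is estimated to be clearly longer.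

Alternative 2: C5–C1 and C5–C6 are cut, leading to the aryl diazoketone A4, reachable in a few steps from thymol A5. In the forward direction, Cu(MeCN)4PF6 (monovalent copper) with a chiral bis(oxazoline) would generate a carbene that adds across the arene bond C1–C6; ring opening would give the 8a-H azulenone A3 (Büchner reaction).
- In favour: the arene supplies the whole seven-membered ring with methyl, isopropyl and oxygen already at C10, C7 and C8. The ortho methyl blocks the other ipso–ortho bond. Both rings form in one step, which equals the chosen plan. The starting material is a commodity, which is better than relying on a natural sesquiterpene.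
- Against: C5 of A3 is α to the C4 ketone and doubly allylic, so it is open to enolisation and hydrogen shifts. The C4 ketone must become C3=C4(Me) by enolisation towards C3, away from that same C5. The triene and enol ether must be taken down to C7–H and C8–H(O) with two new stereocenters under substrate control in a flexible ring while C1=C10 stays.
- Comparison: equal in ring-forming power and better in availability. It is weaker in stereocontrol and in redox economy after the key step. The step count is estimated as similar or slightly higher.

Alternative 3: C1–C5, C2–C3 and C3–C4 are cut, so the five-membered ring is built around external CO from the acyclic allenyne A7, which already carries C7 and C8. In the forward direction, [Rh(CO)2Cl]2 (monovalent rhodium) under CO would join the alkyne C4≡C5, the distal allene bond C1=C2 and CO to give the cross-conjugated dienone A6 (allenic Pauson–Khand reaction).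
- In favour: C1=C10 is the untouched proximal allene bond, so its position is fixed by constitution, which is better than the chosen plan. C7 and C8 are set in an open chain by reliable methods with no selective hydrogenation, also better. Both rings form in one catalytic step, which is equal. No cationic intermediates are involved.
- Against: A6 has oxygen at C3 and the alkene at C4=C5. The ketone must be removed with 1,3-transposition to C3=C4 while hydrogen reaches C5 on the correct face, so C5 is set late and only by relay from a new C3 carbinol. The dienone and its reduction products are prone to ionisation. A7 itself needs a multistep synthesis.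
- Comparison: both plans close the same C1–C5 bond, but the chosen plan sets C5 stereospecifically. The alternative is more flexible for analogues and is estimated to be about half as long again.

Key step: step 4

Assumption: the L-fructose-derived (enantiomeric) Shi ketone is taken as a purchasable catalyst, and the usual spiro transition-state model for E-trisubstituted alkenes is taken to hold for C4=C5 of 1.

## Route

Step 1
Reactants: 1 germacrone, (1(10)E,4E)-germacra-1(10),4,7(11)-trien-8-one
Product: 2 (4S,5S)-4,5-epoxygermacra-1(10),7(11)-dien-8-one
Conditions: L-fructose-derived Shi ketone (30 mol %), KHSO5 (as 2KHSO5·KHSO4·K2SO4), K2CO3, Bu4NHSO4, MeCN–(MeO)2CH2–aq. buffer pH 10.5, 0 °C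
Reagents that add atoms: potassium peroxymonosulfate, [K+].[O-]S(=O)(=O)OO
Why: Shi epoxidation with a chiral dioxirane; the ketone deactivates C7=C11 by conjugation and C1=C10 by proximity, so the remote E-trisubstituted C4=C5 should react first. Compound 1 has no stereocenter and its ring conformers are interconverting mirror images, so the catalyst alone selects the outer face, and the L-series ketone should give the (4S,5S)-epoxide.

Step 2
Reactants: 2 (4S,5S)-4,5-epoxygermacra-1(10),7(11)-dien-8-one
Product: 3 (4S,5S,8S)-4,5-epoxygermacra-1(10),7(11)-dien-8-ol
Conditions: (R)-2-methyl-CBS-oxazaborolidine (20 mol %), catecholborane, toluene, −78 °C; then aq. NaOH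
Reagents that add atoms: none
Why: Corey–Bakshi–Shibata 1,2-reduction of an enone; the alkenyl C7 side is the large group and C9H2 the small one, so the (R)-catalyst should give 8S. Catecholborane at −78 °C should leave the epoxide and the alkenes alone.

Step 3
Reactants: 3 (4S,5S,8S)-4,5-epoxygermacra-1(10),7(11)-dien-8-ol
Product: 4 (4S,5S,8S)-8-(tert-butyldimethylsilyloxy)-4,5-epoxygermacra-1(10),7(11)-diene
Conditions: TBSCl, imidazole, DMAP (cat.), DMF, rt
Reagents that add atoms: tert-butyldimethylsilyl chloride, CC(C)(C)[Si](C)(C)Cl
Why: Silylation under purely basic conditions; a silyl triflate is avoided because its Lewis acidity could open the epoxide early. The ether stops the hydroxyl from attacking C5 and makes the allylic C8–O bond harder to ionise in step 4.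

Step 4
Reactants: 4 (4S,5S,8S)-8-(tert-butyldimethylsilyloxy)-4,5-epoxygermacra-1(10),7(11)-diene
Product: 5 (4S,5S,8S)-8-(tert-butyldimethylsilyloxy)guaia-1(10),7(11)-dien-4-ol
Conditions: p-TsOH (anhydrous, 10 mol %), CH2Cl2, 0 °C → rt
Reagents that add atoms: none
Why: Protonation of the epoxide makes C5 electrophilic; the C1=C10 π bond, held across the ring in the crossed conformation, attacks C5 through C1 opposite the C5–O bond, forming C1–C5 and a tertiary C10 cation that loses the C1 proton to give C1=C10 and the C4 alcohol. The closest known reaction type is the sulfonic-acid-promoted transannular cyclization of 4,5-epoxygermacr-1(10)-enes to 4-hydroxyguai-1(10)-enes. One bond closes both rings: the five-membered ring forms exo to the alkene and endo to the epoxide, the seven-membered ring endo to the alkene and exo to the epoxide. C5 is the center that is set, by stereospecific inversion at the epoxide carbon, so it follows from the catalyst-made (5S)-epoxide; C4 keeps its C–O bond and configuration, and its hydroxyl ends cis to H5. Bonding of C1 to C5 (not C10 to C5, and not opening at C4) is secured by the tertiary C10 cation and the short transannular C1···C5 distance. Loss of H1 over a C9 or C14 hydrogen is favoured because it gives the most substituted alkene and no C8 carbonyl is left to pull the alkene to C9=C10. The allylic C8 oxygen should survive as a poorly basic silyl ether under catalytic, water-free acid at or below room temperature.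

Step 5
Reactants: 5 (4S,5S,8S)-8-(tert-butyldimethylsilyloxy)guaia-1(10),7(11)-dien-4-ol
Product: 6 (4S,5S,8S)-guaia-1(10),7(11)-diene-4,8-diol
Conditions: TBAF, THF, 0 °C → rt
Reagents that add atoms: none
Why: Fluoride-mediated desilylation; the tertiary alcohol and both tetrasubstituted alkenes are inert to fluoride.

Step 6
Reactants: 6 (4S,5S,8S)-guaia-1(10),7(11)-diene-4,8-diol
Product: 7 (4S,5S,7R,8S)-guai-1(10)-ene-4,8-diol
Conditions: [Ir(cod)(PCy3)(py)]PF6 (10 mol %), H2 (1 atm), CH2Cl2, 0 °C → rt, stopped after 1 equiv H2
Reagents that add atoms: none
Why: Hydroxyl-directed homogeneous hydrogenation; allylic 1,3-strain places the C8–O bond roughly perpendicular to the isopropylidene plane, so oxygen-bound iridium should deliver both hydrogens to the face of C7=C11 that carries O8. H7 then ends cis to O8 (7R, isopropyl trans to oxygen). C1=C10 is a ring-fusion tetrasubstituted alkene only homoallylic to the hydroxyls, and no skipped diene or trisubstituted alkene is present at this stage.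

Step 7
Reactants: 8 vanillic acid
Product: 9 4-acetoxy-3-methoxybenzoic acid
Conditions: Ac2O, pyridine, rt; then H2O
Reagents that add atoms: acetic anhydride, CC(=O)OC(C)=O
Why: O-Acetylation of the phenol; any mixed anhydride at the carboxyl group is hydrolysed on aqueous work-up.

Step 8
Reactants: 7 (4S,5S,7R,8S)-guai-1(10)-ene-4,8-diol; 9 4-acetoxy-3-methoxybenzoic acid
Product: 11 (4S,5S,7R,8S)-4-hydroxyguai-1(10)-en-8-yl 4-acetoxy-3-methoxybenzoate, via 4-acetoxy-3-methoxybenzoyl chloride 10 (not isolated)
Conditions: 9, (COCl)2, DMF (cat.), CH2Cl2, 0 °C → rt, evaporate; then 7, Et3N, DMAP, CH2Cl2, 0 °C → rt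
Reagents that add atoms: none
Why: Acid chloride formation followed by DMAP-catalysed acylation; the secondary C8 hydroxyl should react while the tertiary C4 hydroxyl is too hindered. The masked phenol cannot self-condense.

Step 9
Reactants: 11 (4S,5S,7R,8S)-4-hydroxyguai-1(10)-en-8-yl 4-acetoxy-3-methoxybenzoate
Product: 12 (5R,7R,8S)-guaia-1(10),3-dien-8-yl 4-acetoxy-3-methoxybenzoate
Conditions: Ph2S[OC(CF3)2Ph]2, CH2Cl2, −40 → 0 °C
Reagents that add atoms: none
Why: Sulfurane dehydration through an alkoxysulfonium ion with anti elimination; H5 is cis to the leaving oxygen and cannot be anti-periplanar, and of the remaining hydrogens the ring C3–H should give the more stable endocyclic cyclopentene over the exocyclic methylene. The neutral, cold conditions should not isomerise the new skipped diene, and the phenol is still masked so it cannot consume the reagent.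

Step 10
Reactants: 12 (5R,7R,8S)-guaia-1(10),3-dien-8-yl 4-acetoxy-3-methoxybenzoate
Product: 13 (5R,7R,8S)-guaia-1(10),3-dien-8-yl 4-hydroxy-3-methoxybenzoate (target)
Conditions: pyrrolidine, CH2Cl2, 0 °C → rt
Reagents that add atoms: none
Why: Aminolysis of an aryl acetate, an activated ester; the hindered, electron-rich alkyl benzoate should be untouched, and no acid or strong base meets the skipped diene.

## Compound list

1 | germacrone, (1(10)E,4E)-germacra-1(10),4,7(11)-trien-8-one | O=C1C/C(C)=C/CC/C(C)=C/CC1=C(C)C | starting material
2 | (4S,5S)-4,5-epoxygermacra-1(10),7(11)-dien-8-one | O=C1C/C(C)=C/CC[C@]2(C)O[C@H]2CC1=C(C)C | intermediate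
3 | (4S,5S,8S)-4,5-epoxygermacra-1(10),7(11)-dien-8-ol | O[C@H]1C/C(C)=C/CC[C@]2(C)O[C@H]2CC1=C(C)C | intermediate
4 | (4S,5S,8S)-8-(tert-butyldimethylsilyloxy)-4,5-epoxygermacra-1(10),7(11)-diene | CC(C)(C)[Si](C)(C)O[C@H]1C/C(C)=C/CC[C@]2(C)O[C@H]2CC1=C(C)C | intermediate
5 | (4S,5S,8S)-8-(tert-butyldimethylsilyloxy)guaia-1(10),7(11)-dien-4-ol | CC(C)(C)[Si](C)(C)O[C@H]2CC(C)=C3CC[C@](C)(O)[C@H]3CC2=C(C)C | intermediate
6 | (4S,5S,8S)-guaia-1(10),7(11)-diene-4,8-diol | O[C@H]2CC(C)=C3CC[C@](C)(O)[C@H]3CC2=C(C)C | intermediate
7 | (4S,5S,7R,8S)-guai-1(10)-ene-4,8-diol | O[C@H]2CC(C)=C3CC[C@](C)(O)[C@H]3C[C@@H]2C(C)C | intermediate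
8 | vanillic acid | COc1cc(C(=O)O)ccc1O | starting material
9 | 4-acetoxy-3-methoxybenzoic acid | COc1cc(C(=O)O)ccc1OC(C)=O | intermediate
10 | 4-acetoxy-3-methoxybenzoyl chloride (not isolated) | COc1cc(C(=O)Cl)ccc1OC(C)=O | intermediate
11 | (4S,5S,7R,8S)-4-hydroxyguai-1(10)-en-8-yl 4-acetoxy-3-methoxybenzoate | COc1cc(C(=O)O[C@H]2CC(C)=C3CC[C@](C)(O)[C@H]3C[C@@H]2C(C)C)ccc1OC(C)=O | intermediate
12 | (5R,7R,8S)-guaia-1(10),3-dien-8-yl 4-acetoxy-3-methoxybenzoate | COc1cc(C(=O)O[C@H]2CC(C)=C3CC=C(C)[C@H]3C[C@@H]2C(C)C)ccc1OC(C)=O | intermediate
13 | (5R,7R,8S)-guaia-1(10),3-dien-8-yl 4-hydroxy-3-methoxybenzoate | COc1cc(C(=O)O[C@H]2CC(C)=C3CC=C(C)[C@H]3C[C@@H]2C(C)C)ccc1O | target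

## Step count and least certain steps

Total: 10 steps. Longest linear sequence: 9 steps (steps 1–6, 8, 9, 10 from 1); the side branch from 8 is one step.

Step 4 (key step). The most likely failure is partition of the C10 cation: proton loss towards C9 or C14, or capture by a nucleophile. Acid-induced ionisation at the allylic C8 oxygen is the second concern. Both arise because nothing but alkene stability steers the termination. Fallback, from 2 and returning at 6: the cyclization would be run at the ketone level (p-TsOH, CH2Cl2), where conjugation should direct proton loss to C9 and give 4-hydroxyguaia-7(11),9-dien-8-one F1. Deconjugation through the extended dienolate (KOt-Bu, t-BuOH–THF, then cold aqueous AcOH, kinetic protonation at C9) would give (4S,5S)-4-hydroxyguaia-1(10),7(11)-dien-8-one F2. Reduction of F2 with the (R)-oxazaborolidine and catecholborane would give 6 directly, with no silyl group needed. The deconjugation is itself uncertain, because F1 has other acidic γ positions.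

Step 1. Poor discrimination between the two mirror-image ring conformers (low enantioselectivity) or competing oxidation of C1=C10 could occur, because the facial model is being carried over to a medium ring. Fallback, from 1 and returning at 3: mCPBA (CH2Cl2, 0 °C) would give the racemic epoxide, that is 2 with its enantiomer (4R,5R)-4,5-epoxygermacra-1(10),7(11)-dien-8-one F3. The reagent-controlled reduction of step 2 would then convert the pair into 3 and the diastereomer (4R,5R,8S)-4,5-epoxygermacra-1(10),7(11)-dien-8-ol F4, which would be removed by chromatography at the cost of half the material.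

Step 2. Facial selectivity could be eroded if the ring conformation imposed by the epoxide opposes the catalyst. Fallback, from 1 and returning at 4: the order would be reversed. Compound 1 would be reduced first with the same (R)-oxazaborolidine and catecholborane, where no resident stereocenter interferes, to (8S)-germacra-1(10),4,7(11)-trien-8-ol F5. Silylation (TBSCl, imidazole) would give (8S)-8-(tert-butyldimethylsilyloxy)germacra-1(10),4,7(11)-triene F6, and the L-series Shi epoxidation would be run last with limiting oxidant. This fallback gives up the ketone-based site selectivity.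

Step 6. Chemoselectivity could be lost by hydrogen delivery to C1=C10, which is homoallylic to both the C4 and the C8 hydroxyl, because both alkenes are tetrasubstituted and reduce slowly. Fallback, from 5 and returning at 12: the C4 hydroxyl would be removed first. Ph2S[OC(CF3)2Ph]2 on 5 would give (5R,8S)-8-(tert-butyldimethylsilyloxy)guaia-1(10),3,7(11)-triene F7, and TBAF would give (5R,8S)-guaia-1(10),3,7(11)-trien-8-ol F8. The same iridium-catalysed hydrogenation, now directed by the only hydroxyl, would give (5R,7R,8S)-guaia-1(10),3-dien-8-ol F9, and acylation with 10 (Et3N, DMAP) would give 12. This exposes the skipped diene to the catalyst, so it is held in reserve.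

Step 9. Ionisation of the tertiary alkoxysulfonium ion (E1 leakage) could lead to loss of the allylic H5 and a conjugated diene, or elimination could go towards the methyl group. Fallback, from 11 and returning at 12: C1=C10 would be masked. mCPBA (NaHCO3, CH2Cl2) should give the 1,10-epoxide of 11 F10, expected on the face of the C4 hydroxyl; either face serves. The same sulfurane dehydration, which is the known type for 1,10-epoxy-4-hydroxyguaianes, would give the 1,10-epoxide of 12 F11. Deoxygenation with MeReO3 (cat.) and PPh3 would restore C1=C10 and give 12.

## Further compounds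

F1 | step 4 | (4S,5S)-4-hydroxyguaia-7(11),9-dien-8-one (C1 left open, erased on deconjugation) | O=C2C=C(C)C3CC[C@](C)(O)[C@H]3CC2=C(C)C
F2 | step 4 | (4S,5S)-4-hydroxyguaia-1(10),7(11)-dien-8-one | O=C2CC(C)=C3CC[C@](C)(O)[C@H]3CC2=C(C)C
F3 | step 1 | (4R,5R)-4,5-epoxygermacra-1(10),7(11)-dien-8-one | O=C1C/C(C)=C/CC[C@@]2(C)O[C@@H]2CC1=C(C)C
F4 | step 1 | (4R,5R,8S)-4,5-epoxygermacra-1(10),7(11)-dien-8-ol | O[C@H]1C/C(C)=C/CC[C@@]2(C)O[C@@H]2CC1=C(C)C
F5 | step 2 | (8S)-germacra-1(10),4,7(11)-trien-8-ol | O[C@H]1C/C(C)=C/CC/C(C)=C/CC1=C(C)C
F6 | step 2 | (8S)-8-(tert-butyldimethylsilyloxy)germacra-1(10),4,7(11)-triene | CC(C)(C)[Si](C)(C)O[C@H]1C/C(C)=C/CC/C(C)=C/CC1=C(C)C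
F7 | step 6 | (5R,8S)-8-(tert-butyldimethylsilyloxy)guaia-1(10),3,7(11)-triene | CC(C)(C)[Si](C)(C)O[C@H]2CC(C)=C3CC=C(C)[C@H]3CC2=C(C)C
F8 | step 6 | (5R,8S)-guaia-1(10),3,7(11)-trien-8-ol | O[C@H]2CC(C)=C3CC=C(C)[C@H]3CC2=C(C)C
F9 | step 6 | (5R,7R,8S)-guaia-1(10),3-dien-8-ol | O[C@H]2CC(C)=C3CC=C(C)[C@H]3C[C@@H]2C(C)C
F10 | step 9 | 1,10-epoxide of 11 (oxygen on the face of the C4 hydroxyl) | COc1cc(C(=O)O[C@H]2C[C@]4(C)O[C@@]43CC[C@](C)(O)[C@H]3C[C@@H]2C(C)C)ccc1OC(C)=O
F11 | step 9 | 1,10-epoxide of 12 (same face) | COc1cc(C(=O)O[C@H]2C[C@]4(C)O[C@@]43CC=C(C)[C@H]3C[C@@H]2C(C)C)ccc1OC(C)=O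
A1 | alternative 1 | (5R,7R,8S)-8-(tert-butyldimethylsilyloxy)guaia-1(10),3-diene | CC(C)(C)[Si](C)(C)O[C@H]2CC(C)=C3CC=C(C)[C@H]3C[C@@H]2C(C)C
A2 | alternative 1 | eight-membered cyclic sulfone with a C1–SO2–C10 bridge fused to the C3=C4 cyclopentene, C8 silyl ether (C1 and C10 configuration immaterial) | CC(C)(C)[Si](C)(C)O[C@H]2CC(C)S(=O)(=O)C3CC=C(C)[C@H]3C[C@@H]2C(C)C
A3 | alternative 2 | (8aS)-6-methoxy-4-methyl-7-(propan-2-yl)-3,8a-dihydroazulen-1(2H)-one (guaiane numbering: C4 ketone, C8 methyl enol ether) | COC2=CC(C)=C3CCC(=O)[C@H]3C=C2C(C)C
A4 | alternative 2 | 1-diazo-4-[4-methoxy-2-methyl-5-(propan-2-yl)phenyl]butan-2-one | COc1cc(C)c(CCC(=O)C=[N+]=[N-])cc1C(C)C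
A5 | alternative 2 | thymol | Cc1ccc(C(C)C)c(O)c1
A6 | alternative 3 | (7R,8S)-8-(tert-butyldimethylsilyloxy)guaia-1(10),4-dien-3-one | CC(C)(C)[Si](C)(C)O[C@H]2CC(C)=C3CC(=O)C(C)=C3C[C@@H]2C(C)C
A7 | alternative 3 | (5S,6R)-5-(tert-butyldimethylsilyloxy)-3-methyl-6-(propan-2-yl)deca-1,2-dien-8-yne | CC(C)(C)[Si](C)(C)O[C@@H](CC(C)=C=C)[C@H](CC#CC)C(C)C
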